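## Structural features

The target is built from two isoflavan units. The upper 7-hydroxychroman (benzo ring A; pyran atoms O1, C2, C3, C4) carries ring B (2-hydroxy-4-methoxyphenyl) on C3 and the central ring E on C4. The lower 7-hydroxychroman (benzo ring D) is bonded through its C3 to ring E. Ring E is numbered here E1 (bonded to lower C3), E2 (OH), E3 (H), E4 (OMe), E5 (bonded to upper C4), E6 (H). There are three stereocentres: upper C3 (R) and C4 (S) are adjacent and trans on the pyran ring, and lower C3 (R) is separated from them by ring E. The four phenols are oxidisable, and the doubly benzylic C4, flanked by two resorcinol-type rings, can ionise or lose an aryl group under acid, so cationic chemistry at C4 and strong acid late in the route are avoided. The real difficulty is the upper C3/C4 pair: two vicinal benzylic methines, one bearing two different electron-rich aryl groups, to be set in relative and absolute sense with no help from the remote lower centre. The key step uses the fact that C3 and C4 each need one aryl group from outside (ring B on C3, ring A carbon C4a on C4) while C4 already belongs to ring E. An (E)-styrenyl boron unit on E5 therefore maps onto C4=C3–B, the two aryl groups can be added anti across it, and the boron left on C3 marks the place of C2. Rings A and D are the same 4-oxygenated 2-hydroxyphenyl unit and rings B and E the same 2-hydroxy-4-methoxyphenyl unit, so two building blocks each serve twice.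

## Logic of the disconnections

32 to 31: the four O–CH2Ph bonds are cut. The phenols are carried as benzyl ethers so that every intermediate tolerates organolithium, palladium and peroxide chemistry, and one neutral step ends the route. The forward step must cleave only O-benzyl bonds; no ring C–O bond is benzylic at oxygen and C–C bonds at C4 are inert to hydrogenolysis.

31 to 30 to 29: the upper O1–C2 bond is cut, then the O–CH2OMe bond on the ring A oxygen. A primary C–O bond is made by SN2 without touching C3 or C4, and the chroman becomes an acyclic 2,3,3-triarylpropanol. The demand is that only the ring A phenol is free at ring closure (a free ring B phenol would close a five-membered ring onto C2), hence methoxymethyl on ring A against benzyl elsewhere, and that the methoxymethyl group leaves under conditions too mild to ionise C4.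

29 to 26: the C2–C3 bond and the C2–O bond are cut, C2 coming from a chloromethyl carbenoid inserted into the C3–B bond. This removes one carbon and leaves boron directly on C3, which is what the key step delivers. The insertion must occur at a congested boron and with retention at C3.

26 to 23, 7 and 5: the C3–ring B bond and the C4–C4a bond are cut. Three pieces of comparable size result, both upper stereocentres are traced to one alkene geometry and one chiral ligand, and no cation at C4 is needed. The forward step must favour the metallate shift over direct transfer of a group from boron to palladium, and must select one alkene face.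

23 to 22 to 19 and 20: the diol on boron is exchanged and the C3=C4 double bond is cut to the ring E aldehyde carbon and a diborylmethane carbon. The ring E partner becomes an aldehyde that carries the finished lower isoflavan. The demands are E geometry and a boron ligand bulky enough for a β-substituted alkenylboron.

19 to 18 to 17 to 14: the lower O1–C2 bond, the ring D methoxymethyl ether and the aldehyde acetal, then the lower C2–C3 and C2–O bonds are cut, by the same logic as in the upper unit. One acid step must unmask the phenol and the aldehyde together.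

14 to 10, 11 and 5: the lower C3–E1 bond and the lower C4–C4a bond (ring D) are cut across a vinylboron linchpin. Three simple pieces result and 5 is used a second time. The forward step must set lower C3 by catalyst control, and the ring E aldehyde must be masked against the aryllithium.

10 to 9 to 7 to 6: the acetal C–O bonds, the E5–CHO bond and the O-benzyl bond are cut. Compound 7 is also the source of ring B. The formylation must go para to the benzyloxy group.

5 to 4 to 2 to 1: the S–O bond, the aryl C–O bond (formed by oxidative aryl migration from the aldehyde) and the O–CH2OMe bond are cut. The aryl group, not hydrogen, must migrate.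

## Other disconnections considered

Alternative 1: Ring E is removed altogether, so bonds E1–E2, E2–E3, E4–E5 and E5–E6 are formed last. In the forward sense the diazo enone A2 (upper C4 on the diazo carbon, lower C3 at the far end of the enone) undergoes Wolff rearrangement to a vinylketene. Methoxyacetylene A3 adds by [2+2] cycloaddition, the four-membered ring opens and the resulting dienylketene closes to the phenol A1 with the E2 hydroxyl free (Danheiser benzannulation). In its favour, the substitution pattern of ring E is fixed by the mechanism, the two chromans are made apart and joined very late, and the E2 phenol emerges differentiated. Against it here, the step creates no stereocentre, so the trans C3/C4 pair must already be present in A2, where C4 sits on a carbene precursor and 1,2-hydride shift can compete with the Wolff shift. Lower C3 is γ to the enone carbonyl and may be lost by dienolisation, and A3 is volatile and unstable. On regiocontrol of ring E and on convergence this plan is the better of the two, since the chosen route relies on a regioselective formylation. On the central stereochemical problem it is weaker, because it leaves that problem to earlier steps, and it would be longer, since both chromans need two-carbon handles.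

Alternative 2: The lower C3–E1 and lower C4–ring D bonds are cut and made last. The aryllithium from bromide A5, which carries the complete upper chroman, adds to 11, and the ate complex couples with 5 under Pd(OAc)2 and a MandyPhos ligand to give the secondary boronic ester A4. Homologation, oxidation and ring closure follow. In its favour, this is the best-documented form of the reaction (unsubstituted vinylboron, pinacol ester sufficient), so on precedent it is better than step 13, and the catalyst sets lower C3 without reference to the upper centres. Against it, the upper C3/C4 pair is left to an earlier step, most plausibly the very coupling chosen here. Ring E would then have to carry a halide through an ate complex and zerovalent palladium, and tert-butyllithium would be used on a late, valuable intermediate. The comparison is one of order: the chosen route uses this same disconnection in step 7 on small fragments, and the number of operations is equal. Alternative 2 would test the less certain β-aryl coupling early on cheap material, which is a point in its favour. The chosen order keeps the ring E handle a simple masked aldehyde.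

Alternative 3: The C3–C4 bond and the O1–C2 acyl bond are cut. The arylacetic acid A7, activated as its pivalic mixed anhydride, is turned by a chiral isothiourea into an ammonium enolate that adds to the methide carbon of the ortho-quinone methide A8. The ring A phenoxide then releases the catalyst and closes the trans-dihydrocoumarin A6. In its favour, it needs no organometallic reagent, forms the pyran ring and both stereocentres in one step, and the trans isomer is the thermodynamically favoured one. After the key step only reduction, ring closure and hydrogenolysis remain, fewer operations than the chosen plan needs there, so on this point it is the better. Against it, A8 carries an electron-rich aryl group on the methide carbon, which lowers its electrophilicity and makes facial control at C4 less certain than for the simple methides on which this catalysis rests. C3 of A6 is acidic and C2 is at the wrong oxidation level. A8 is also the conjugate base of the C4 cation that the chosen plan avoids. Mechanistically, the chosen step derives the trans relation stereospecifically from alkene geometry, whereas here it rests on kinetic or thermodynamic diastereoselection. This chemistry is retained as the fallback for step 13.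

Key step: step 13

Remarks before the steps:
- cis-1,2-Dimethylacenaphthene-1,2-diol (mac diol) is treated as a purchasable reagent; otherwise it is one operation from acenaphthenequinone and a methyl-metal reagent.
- The same enantiomer of MandyPhos is written for steps 7 and 13 because both need palladium on the same topological face of the C=C–B unit; which hand this is would be confirmed on a model, and the antipode is equally available.
- The alkenylboron partner of step 13 carries the mac diol, not pinacol, because a β-substituted alkenylboron ate complex with pinacol is expected to transfer its organic groups to palladium directly.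
- The ring E aldehyde needs OMe ortho and OBn para to the formyl carbon. It is made by para-formylation of 7, since 2-hydroxy-4-methoxybenzaldehyde would place the two oxygens the wrong way round relative to the alkenyl carbon.

## Route

Step 1
Reactants: 1 4-(benzyloxy)-2-hydroxybenzaldehyde
Product: 2 4-(benzyloxy)-2-(methoxymethoxy)benzaldehyde
Conditions: MOMCl, i-Pr2NEt, CH2Cl2, 0 °C to rt
Reagents that add atoms: chloromethyl methyl ether (COCCl)
Why: O-Alkylation of the phenol (methoxymethyl protection); the acetal masks the future O1 of both chromans orthogonally to the benzyl ethers and is small enough to sit ortho to the triflate.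

Step 2
Reactants: 2 4-(benzyloxy)-2-(methoxymethoxy)benzaldehyde
Product: 4 4-(benzyloxy)-2-(methoxymethoxy)phenol, via aryl formate 3 (not isolated)
Conditions: mCPBA, CH2Cl2, 0 °C to rt; NaHCO3 (aq) wash; K2CO3 (cat.), MeOH, rt
Reagents that add atoms: 3-chloroperbenzoic acid (O=C(OO)c1cccc(Cl)c1)
Why: Baeyer–Villiger (Dakin-type) oxidation; the ortho,para-dialkoxyaryl group migrates in preference to hydrogen, and the formate is cleaved by methanolysis.

Step 3
Reactants: 4 4-(benzyloxy)-2-(methoxymethoxy)phenol
Product: 5 4-(benzyloxy)-2-(methoxymethoxy)phenyl trifluoromethanesulfonate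
Conditions: Tf2O, pyridine, CH2Cl2, 0 °C
Reagents that add atoms: trifluoromethanesulfonic anhydride (O=S(=O)(OS(=O)(=O)C(F)(F)F)C(F)(F)F)
Why: O-Sulfonylation of a phenol under basic conditions that leave the acetal untouched; 5 is the electrophile for rings D and A.

Step 4
Reactants: 6 2-bromo-5-methoxyphenol
Product: 7 1-(benzyloxy)-2-bromo-5-methoxybenzene
Conditions: BnBr, K2CO3, DMF, rt
Reagents that add atoms: benzyl bromide (BrCc1ccccc1)
Why: Williamson ether synthesis; 7 is both the source of ring B and the precursor of ring E.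

Step 5
Reactants: 7 1-(benzyloxy)-2-bromo-5-methoxybenzene
Product: 9 4-(benzyloxy)-5-bromo-2-methoxybenzaldehyde, via aryl iminium salt 8 (not isolated)
Conditions: POCl3, DMF, 0 °C then 70 °C; then ice-water
Reagents that add atoms: N,N-dimethylformamide (CN(C)C=O); water (O)
Why: Vilsmeier–Haack formylation; the position para to OBn and ortho to OMe is the only doubly activated open site, since the position para to OMe holds bromine and the one between the two oxygens is hindered.

Step 6
Reactants: 9 4-(benzyloxy)-5-bromo-2-methoxybenzaldehyde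
Product: 10 2-[4-(benzyloxy)-5-bromo-2-methoxyphenyl]-1,3-dioxolane
Conditions: HOCH2CH2OH, p-TsOH·H2O (cat.), toluene, reflux, Dean–Stark trap
Reagents that add atoms: ethane-1,2-diol (OCCO)
Why: Acetalisation with azeotropic removal of water; the aldehyde must be masked against tert-butyllithium and the aryllithium of step 7.

Step 7
Reactants: 10 2-[4-(benzyloxy)-5-bromo-2-methoxyphenyl]-1,3-dioxolane; 11 4,4,5,5-tetramethyl-2-vinyl-1,3,2-dioxaborolane; 5 4-(benzyloxy)-2-(methoxymethoxy)phenyl trifluoromethanesulfonate
Product: 14 2-[(1R)-2-[4-(benzyloxy)-2-(methoxymethoxy)phenyl]-1-[2-(benzyloxy)-5-(1,3-dioxolan-2-yl)-4-methoxyphenyl]ethyl]-4,4,5,5-tetramethyl-1,3,2-dioxaborolane, via aryllithium 12 (not isolated), via lithium vinylborate complex 13 (not isolated)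
Conditions: t-BuLi (2 equiv), Et2O, −78 °C; 11, −78 °C to rt; solvent changed to THF; 5, Pd(OAc)2 (2 mol%), (Sp,Sp)-MandyPhos (2.4 mol%), NaOTf, THF, 60 °C
Reagents that add atoms: none
Why: Palladium-catalysed enantioselective conjunctive cross-coupling of a vinylboron ate complex with an aryl triflate: the arylpalladium cation from 5 binds the vinyl group, ring E shifts from boron to the boron-bearing carbon anti to palladium, and reductive elimination puts ring D on the terminal carbon. Lower C3 (R) is set by the ligand-controlled choice of alkene face; NaOTf removes bromide from solution so that palladium stays cationic.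

Step 8
Reactants: 14 2-[(1R)-2-[4-(benzyloxy)-2-(methoxymethoxy)phenyl]-1-[2-(benzyloxy)-5-(1,3-dioxolan-2-yl)-4-methoxyphenyl]ethyl]-4,4,5,5-tetramethyl-1,3,2-dioxaborolane
Product: 17 (2R)-3-[4-(benzyloxy)-2-(methoxymethoxy)phenyl]-2-[2-(benzyloxy)-5-(1,3-dioxolan-2-yl)-4-methoxyphenyl]propan-1-ol, via chloromethyl borate complex 15 (not isolated), via homologated pinacol boronate 16 (not isolated)
Conditions: BrCH2Cl, n-BuLi, THF, −78 °C to rt; then NaOH (aq), H2O2, 0 °C to rt
Reagents that add atoms: bromochloromethane (ClCBr); hydrogen peroxide (OO)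
Why: Matteson homologation: the carbenoid adds to boron and the benzylic carbon migrates with retention, displacing chloride; the primary C–B bond is then oxidised, so the stereocentre is not touched in either stage.

Step 9
Reactants: 17 (2R)-3-[4-(benzyloxy)-2-(methoxymethoxy)phenyl]-2-[2-(benzyloxy)-5-(1,3-dioxolan-2-yl)-4-methoxyphenyl]propan-1-ol
Product: 18 4-(benzyloxy)-5-[(2R)-1-[4-(benzyloxy)-2-hydroxyphenyl]-3-hydroxypropan-2-yl]-2-methoxybenzaldehyde
Conditions: HCl (3 M aq), THF, 45 °C
Reagents that add atoms: water (O)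
Why: Acid hydrolysis of the phenolic methoxymethyl ether and of the dioxolane in one operation; benzyl ethers are stable, and this fragment has no acid-labile diarylmethine.

Step 10
Reactants: 18 4-(benzyloxy)-5-[(2R)-1-[4-(benzyloxy)-2-hydroxyphenyl]-3-hydroxypropan-2-yl]-2-methoxybenzaldehyde
Product: 19 4-(benzyloxy)-5-[(3R)-7-(benzyloxy)-3,4-dihydro-2H-chromen-3-yl]-2-methoxybenzaldehyde
Conditions: PPh3, DIAD, THF, 0 °C to rt
Reagents that add atoms: none
Why: Intramolecular Mitsunobu etherification (6-exo-tet SN2 at the primary carbon); only the ring D phenol is free, the ring E oxygen is benzylated, and the stereocentre is not involved.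

Step 11
Reactants: 19 4-(benzyloxy)-5-[(3R)-7-(benzyloxy)-3,4-dihydro-2H-chromen-3-yl]-2-methoxybenzaldehyde; 20 bis(4,4,5,5-tetramethyl-1,3,2-dioxaborolan-2-yl)methane
Product: 22 (3R)-7-(benzyloxy)-3-{2-(benzyloxy)-4-methoxy-5-[(E)-2-(4,4,5,5-tetramethyl-1,3,2-dioxaborolan-2-yl)ethenyl]phenyl}-3,4-dihydro-2H-chromene, via lithiated diborylmethane 21 (not isolated)
Conditions: LiTMP, THF, 0 °C; then 19, −78 °C to rt
Reagents that add atoms: none
Why: Boron-Wittig olefination: the α-boryl carbanion adds to the aldehyde and syn elimination of boron and oxygen gives the alkenylboronate, with the aryl group and the remaining boron trans (E).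

Step 12
Reactants: 22 (3R)-7-(benzyloxy)-3-{2-(benzyloxy)-4-methoxy-5-[(E)-2-(4,4,5,5-tetramethyl-1,3,2-dioxaborolan-2-yl)ethenyl]phenyl}-3,4-dihydro-2H-chromene
Product: 23 (E)-alkenylboronic ester of cis-1,2-dimethylacenaphthene-1,2-diol (mac ester) carrying the same ring E and lower (3R)-chroman as 22
Conditions: mac diol (1.2 equiv), FeCl3 (5 mol%), imidazole (15 mol%), MeCN/H2O, rt
Reagents that add atoms: cis-1,2-dimethylacenaphthene-1,2-diol (C[C@]1(O)c2cccc3cccc(c23)[C@@]1(C)O)
Why: Lewis-acid-catalysed transesterification at boron; the rigid cis-diol forms the more stable five-membered ester and pinacol is washed out, with the alkene geometry unaffected.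

Step 13
Reactants: 7 1-(benzyloxy)-2-bromo-5-methoxybenzene; 23 (E)-alkenylboronic mac ester of ring E; 5 4-(benzyloxy)-2-(methoxymethoxy)phenyl trifluoromethanesulfonate
Product: 26 mac ester of (1R,2S)-1-[2-(benzyloxy)-4-methoxyphenyl]-2-[4-(benzyloxy)-2-(methoxymethoxy)phenyl]-2-{4-(benzyloxy)-5-[(3R)-7-(benzyloxy)-3,4-dihydro-2H-chromen-3-yl]-2-methoxyphenyl}ethylboronic acid, via aryllithium 24 (not isolated), via lithium alkenylborate complex 25 (not isolated)
Conditions: t-BuLi (2 equiv), Et2O, −78 °C; 23, THF, −78 °C to rt; 5, Pd(OAc)2 (3 mol%), (Sp,Sp)-MandyPhos (3.6 mol%), NaOTf, THF, 60 °C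
Reagents that add atoms: none
Why: Oxidative addition of 5 to zerovalent palladium (formed from Pd(OAc)2 and the bisphosphine) gives a cationic arylpalladium species that binds the alkene of 25; ring B then shifts from boron to C3 on the face opposite palladium while palladium bonds to C4, and reductive elimination with retention joins C4 to C4a. The closest known reaction type is the palladium/MandyPhos-catalysed enantioselective conjunctive cross-coupling of β-substituted alkenylboron ate complexes bearing a hindered diol with aryl triflates; a β-aryl group and two ortho-alkoxy partners are new substrates within that class. No ring is closed. C4 (S) is set by the alkene face that the chiral ligand lets palladium bind, and C3 (R) follows stereospecifically from the E geometry and the anti metallate shift, which gives the anti pair that becomes trans on the pyran ring. The remote lower C3 exerts no control, so the wrong facial isomer would be a diastereomer and in principle separable. The step needs the metallate shift to outrun direct transfer of the alkenyl or aryl group from boron to palladium; the bulky mac diol is there to slow that transfer, and the triflate leaving group and NaOTf keep palladium cationic and free of halide. The medium is basic to neutral throughout, so no cation is formed at C4 and the benzyl and methoxymethyl ethers are inert.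

Step 14
Reactants: 26 mac ester of the (1R,2S)-triarylethylboronic acid
Product: 29 (2R,3S)-3-[4-(benzyloxy)-2-(methoxymethoxy)phenyl]-3-{4-(benzyloxy)-5-[(3R)-7-(benzyloxy)-3,4-dihydro-2H-chromen-3-yl]-2-methoxyphenyl}-2-[2-(benzyloxy)-4-methoxyphenyl]propan-1-ol, via chloromethyl borate complex 27 (not isolated), via homologated mac boronate 28 (not isolated)
Conditions: BrCH2Cl, n-BuLi, THF, −78 °C to rt; then NaOH (aq), H2O2, 0 °C to rt
Reagents that add atoms: bromochloromethane (ClCBr); hydrogen peroxide (OO)
Why: Matteson homologation inserts C2 into the C3–B bond with retention at C3, and oxidation of the new primary C–B bond gives the C2 alcohol and releases the mac diol; C4 is not involved.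

Step 15
Reactants: 29 (2R,3S)-triarylpropanol methoxymethyl ether
Product: 30 (2R,3S)-3-[4-(benzyloxy)-2-hydroxyphenyl]-3-{4-(benzyloxy)-5-[(3R)-7-(benzyloxy)-3,4-dihydro-2H-chromen-3-yl]-2-methoxyphenyl}-2-[2-(benzyloxy)-4-methoxyphenyl]propan-1-ol
Conditions: ZnBr2, n-PrSH, CH2Cl2, 0 °C to rt
Reagents that add atoms: none
Why: Lewis acid and thiol cleave the phenolic methoxymethyl ether by capture of the methoxymethyl group on sulfur, under conditions too mild to ionise the diarylmethine C4 or to cleave benzyl ethers.

Step 16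
Reactants: 30 (2R,3S)-triarylpropanol with free ring A phenol
Product: 31 (3R,4S)-7-(benzyloxy)-4-{4-(benzyloxy)-5-[(3R)-7-(benzyloxy)-3,4-dihydro-2H-chromen-3-yl]-2-methoxyphenyl}-3-[2-(benzyloxy)-4-methoxyphenyl]-3,4-dihydro-2H-chromene
Conditions: PPh3, DIAD, THF, 0 °C to rt
Reagents that add atoms: none
Why: Intramolecular Mitsunobu etherification closes O1–C2 by SN2 at the primary carbon; the ring B oxygen is benzylated, so only the six-membered ring can form, and C3 and C4 keep their configuration.

Step 17
Reactants: 31 tetra-O-benzyl ether of the target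
Product: 32 (3R,4S)-4-{4-hydroxy-5-[(3R)-7-hydroxy-3,4-dihydro-2H-chromen-3-yl]-2-methoxyphenyl}-3-(2-hydroxy-4-methoxyphenyl)-3,4-dihydro-2H-chromen-7-ol (target)
Conditions: H2 (1 atm), Pd(OH)2/C, EtOAc/MeOH, rt
Reagents that add atoms: none
Why: Hydrogenolysis of the four aryl benzyl ethers under neutral conditions; the chroman C–O bonds are not benzylic at oxygen and the stereocentres are not epimerisable under these conditions.

## Compound list

1 | 4-(benzyloxy)-2-hydroxybenzaldehyde | O=Cc1ccc(OCc2ccccc2)cc1O | starting material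
2 | 4-(benzyloxy)-2-(methoxymethoxy)benzaldehyde | COCOc1cc(OCc2ccccc2)ccc1C=O | intermediate
3 | 4-(benzyloxy)-2-(methoxymethoxy)phenyl formate | COCOc1cc(OCc2ccccc2)ccc1OC=O | intermediate
4 | 4-(benzyloxy)-2-(methoxymethoxy)phenol | COCOc1cc(OCc2ccccc2)ccc1O | intermediate
5 | 4-(benzyloxy)-2-(methoxymethoxy)phenyl trifluoromethanesulfonate | COCOc1cc(OCc2ccccc2)ccc1OS(=O)(=O)C(F)(F)F | intermediate
6 | 2-bromo-5-methoxyphenol | COc1ccc(Br)c(O)c1 | starting material
7 | 1-(benzyloxy)-2-bromo-5-methoxybenzene | COc1ccc(Br)c(OCc2ccccc2)c1 | intermediate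
8 | N-{[4-(benzyloxy)-5-bromo-2-methoxyphenyl]methylidene}-N-methylmethanaminium dichlorophosphate | COc1cc(OCc2ccccc2)c(Br)cc1C=[N+](C)C.[O-]P(=O)(Cl)Cl | intermediate
9 | 4-(benzyloxy)-5-bromo-2-methoxybenzaldehyde | COc1cc(OCc2ccccc2)c(Br)cc1C=O | intermediate
10 | 2-[4-(benzyloxy)-5-bromo-2-methoxyphenyl]-1,3-dioxolane | COc1cc(OCc2ccccc2)c(Br)cc1C1OCCO1 | intermediate
11 | 4,4,5,5-tetramethyl-2-vinyl-1,3,2-dioxaborolane | C=CB1OC(C)(C)C(C)(C)O1 | starting material
12 | [2-(benzyloxy)-5-(1,3-dioxolan-2-yl)-4-methoxyphenyl]lithium | [Li]c1cc(C2OCCO2)c(OC)cc1OCc1ccccc1 | intermediate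
13 | lithium [2-(benzyloxy)-5-(1,3-dioxolan-2-yl)-4-methoxyphenyl](ethenyl)(pinacolato)borate | [Li+].C=C[B-]1(c2cc(C3OCCO3)c(OC)cc2OCc2ccccc2)OC(C)(C)C(C)(C)O1 | intermediate
14 | 2-[(1R)-2-[4-(benzyloxy)-2-(methoxymethoxy)phenyl]-1-[2-(benzyloxy)-5-(1,3-dioxolan-2-yl)-4-methoxyphenyl]ethyl]-4,4,5,5-tetramethyl-1,3,2-dioxaborolane | COc1cc(OCc2ccccc2)c([C@@H](Cc2ccc(OCc3ccccc3)cc2OCOC)B2OC(C)(C)C(C)(C)O2)cc1C1OCCO1 | intermediate
15 | lithium (chloromethyl)borate complex of 14 | [Li+].COc1cc(OCc2ccccc2)c([C@@H](Cc2ccc(OCc3ccccc3)cc2OCOC)[B-]2(CCl)OC(C)(C)C(C)(C)O2)cc1C1OCCO1 | intermediate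
16 | 2-[(2R)-3-[4-(benzyloxy)-2-(methoxymethoxy)phenyl]-2-[2-(benzyloxy)-5-(1,3-dioxolan-2-yl)-4-methoxyphenyl]propyl]-4,4,5,5-tetramethyl-1,3,2-dioxaborolane | COc1cc(OCc2ccccc2)c([C@@H](Cc2ccc(OCc3ccccc3)cc2OCOC)CB2OC(C)(C)C(C)(C)O2)cc1C1OCCO1 | intermediate
17 | (2R)-3-[4-(benzyloxy)-2-(methoxymethoxy)phenyl]-2-[2-(benzyloxy)-5-(1,3-dioxolan-2-yl)-4-methoxyphenyl]propan-1-ol | COc1cc(OCc2ccccc2)c([C@@H](Cc2ccc(OCc3ccccc3)cc2OCOC)CO)cc1C1OCCO1 | intermediate
18 | 4-(benzyloxy)-5-[(2R)-1-[4-(benzyloxy)-2-hydroxyphenyl]-3-hydroxypropan-2-yl]-2-methoxybenzaldehyde | COc1cc(OCc2ccccc2)c([C@@H](Cc2ccc(OCc3ccccc3)cc2O)CO)cc1C=O | intermediate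
19 | 4-(benzyloxy)-5-[(3R)-7-(benzyloxy)-3,4-dihydro-2H-chromen-3-yl]-2-methoxybenzaldehyde | COc1cc(OCc2ccccc2)c([C@@H]2COc3cc(OCc4ccccc4)ccc3C2)cc1C=O | intermediate
20 | bis(4,4,5,5-tetramethyl-1,3,2-dioxaborolan-2-yl)methane | CC1(C)OB(CB2OC(C)(C)C(C)(C)O2)OC1(C)C | starting material
21 | [bis(4,4,5,5-tetramethyl-1,3,2-dioxaborolan-2-yl)methyl]lithium | [Li]C(B1OC(C)(C)C(C)(C)O1)B1OC(C)(C)C(C)(C)O1 | intermediate
22 | (3R)-7-(benzyloxy)-3-{2-(benzyloxy)-4-methoxy-5-[(E)-2-(4,4,5,5-tetramethyl-1,3,2-dioxaborolan-2-yl)ethenyl]phenyl}-3,4-dihydro-2H-chromene | COc1cc(OCc2ccccc2)c([C@@H]2COc3cc(OCc4ccccc4)ccc3C2)cc1/C=C/B1OC(C)(C)C(C)(C)O1 | intermediate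
23 | [(E)-2-{4-(benzyloxy)-5-[(3R)-7-(benzyloxy)-3,4-dihydro-2H-chromen-3-yl]-2-methoxyphenyl}ethenyl]boronic acid, cyclic ester with cis-1,2-dimethylacenaphthene-1,2-diol | COc1cc(OCc2ccccc2)c([C@@H]2COc3cc(OCc4ccccc4)ccc3C2)cc1/C=C/B1O[C@@]2(C)c3cccc4cccc(c34)[C@@]2(C)O1 | intermediate
24 | [2-(benzyloxy)-4-methoxyphenyl]lithium | [Li]c1ccc(OC)cc1OCc1ccccc1 | intermediate
25 | lithium borate complex of 23 with the 2-(benzyloxy)-4-methoxyphenyl group on boron (configuration at boron not defined) | [Li+].COc1ccc([B-]2(/C=C/c3cc([C@@H]4COc5cc(OCc6ccccc6)ccc5C4)c(OCc4ccccc4)cc3OC)O[C@@]3(C)c4cccc5cccc(c45)[C@@]3(C)O2)c(OCc2ccccc2)c1 | intermediate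
26 | (1R,2S)-1-[2-(benzyloxy)-4-methoxyphenyl]-2-[4-(benzyloxy)-2-(methoxymethoxy)phenyl]-2-{4-(benzyloxy)-5-[(3R)-7-(benzyloxy)-3,4-dihydro-2H-chromen-3-yl]-2-methoxyphenyl}ethylboronic acid, cyclic ester with cis-1,2-dimethylacenaphthene-1,2-diol | COc1ccc([C@H](B2O[C@@]3(C)c4cccc5cccc(c45)[C@@]3(C)O2)[C@@H](c2ccc(OCc3ccccc3)cc2OCOC)c2cc([C@@H]3COc4cc(OCc5ccccc5)ccc4C3)c(OCc3ccccc3)cc2OC)c(OCc2ccccc2)c1 | intermediate
27 | lithium (chloromethyl)borate complex of 26 (configuration at boron not defined) | [Li+].COc1ccc([C@H]([B-]2(CCl)O[C@@]3(C)c4cccc5cccc(c45)[C@@]3(C)O2)[C@@H](c2ccc(OCc3ccccc3)cc2OCOC)c2cc([C@@H]3COc4cc(OCc5ccccc5)ccc4C3)c(OCc3ccccc3)cc2OC)c(OCc2ccccc2)c1 | intermediate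
28 | (2R,3S)-2-[2-(benzyloxy)-4-methoxyphenyl]-3-[4-(benzyloxy)-2-(methoxymethoxy)phenyl]-3-{4-(benzyloxy)-5-[(3R)-7-(benzyloxy)-3,4-dihydro-2H-chromen-3-yl]-2-methoxyphenyl}propylboronic acid, cyclic ester with cis-1,2-dimethylacenaphthene-1,2-diol | COc1ccc([C@H](CB2O[C@@]3(C)c4cccc5cccc(c45)[C@@]3(C)O2)[C@@H](c2ccc(OCc3ccccc3)cc2OCOC)c2cc([C@@H]3COc4cc(OCc5ccccc5)ccc4C3)c(OCc3ccccc3)cc2OC)c(OCc2ccccc2)c1 | intermediate
29 | (2R,3S)-3-[4-(benzyloxy)-2-(methoxymethoxy)phenyl]-3-{4-(benzyloxy)-5-[(3R)-7-(benzyloxy)-3,4-dihydro-2H-chromen-3-yl]-2-methoxyphenyl}-2-[2-(benzyloxy)-4-methoxyphenyl]propan-1-ol | COc1ccc([C@H](CO)[C@@H](c2ccc(OCc3ccccc3)cc2OCOC)c2cc([C@@H]3COc4cc(OCc5ccccc5)ccc4C3)c(OCc3ccccc3)cc2OC)c(OCc2ccccc2)c1 | intermediate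
30 | (2R,3S)-3-[4-(benzyloxy)-2-hydroxyphenyl]-3-{4-(benzyloxy)-5-[(3R)-7-(benzyloxy)-3,4-dihydro-2H-chromen-3-yl]-2-methoxyphenyl}-2-[2-(benzyloxy)-4-methoxyphenyl]propan-1-ol | COc1ccc([C@H](CO)[C@@H](c2ccc(OCc3ccccc3)cc2O)c2cc([C@@H]3COc4cc(OCc5ccccc5)ccc4C3)c(OCc3ccccc3)cc2OC)c(OCc2ccccc2)c1 | intermediate
31 | (3R,4S)-7-(benzyloxy)-4-{4-(benzyloxy)-5-[(3R)-7-(benzyloxy)-3,4-dihydro-2H-chromen-3-yl]-2-methoxyphenyl}-3-[2-(benzyloxy)-4-methoxyphenyl]-3,4-dihydro-2H-chromene | COc1ccc([C@@H]2COc3cc(OCc4ccccc4)ccc3[C@H]2c2cc([C@@H]3COc4cc(OCc5ccccc5)ccc4C3)c(OCc3ccccc3)cc2OC)c(OCc2ccccc2)c1 | intermediate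
32 | (3R,4S)-4-{4-hydroxy-5-[(3R)-7-hydroxy-3,4-dihydro-2H-chromen-3-yl]-2-methoxyphenyl}-3-(2-hydroxy-4-methoxyphenyl)-3,4-dihydro-2H-chromen-7-ol | COc1ccc([C@@H]2COc3cc(O)ccc3[C@H]2c2cc([C@@H]3COc4cc(O)ccc4C3)c(O)cc2OC)c(O)c1 | target

## Step count and least certain steps

Total: 17 steps. Longest linear sequence: 14 steps (steps 4 to 17, from 6 to 32). The triflate branch (steps 1 to 3) joins at steps 7 and 13.

Step 13 (key step). Most likely to go wrong: direct transfer of the alkenyl or the aryl group from boron to palladium (plain cross-coupling) in place of the metallate shift. A β-aryl alkene flanked by an ortho-methoxy group binds palladium poorly, and both coupling partners are ortho-oxygenated. Further risks are β-hydride elimination from the benzylic alkylpalladium intermediate and incomplete facial selectivity. The fallback abandons the boron route to the upper ring and uses an ortho-quinone methide; it sets out from 19 and 7 and returns at 30. Aldehyde 19 is condensed with the bromomagnesium salt of 3-(benzyloxy)phenol (ortho-specific hydroxyalkylation) to the 2-hydroxybenzhydrol F1, and p-toluenesulfinic acid converts F1 into the sulfone F2. Bromide 7 is coupled under palladium catalysis with the Reformatsky reagent of tert-butyl bromoacetate to the ester F3, and trifluoroacetic acid frees the arylacetic acid F4. F4, activated with pivaloyl chloride, and F2 are combined with a chiral isothiourea (HyperBTM) and base. Loss of sulfinate unmasks the quinone methide, the ammonium enolate adds to C4, and the phenoxide closes the trans-dihydrocoumarin F5. LiAlH4 reduces F5 to 30.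

Step 14. Most likely to go wrong: slow capture of the short-lived carbenoid by a boron atom that is shielded by the mac diol and three neighbouring aryl groups, so that the carbenoid decomposes first, or migration of oxygen in place of carbon. The fallback replaces the carbenoid by a stable nucleophile and removes the extra carbon afterwards; it sets out from 26 and returns at 29. Vinyllithium adds to 26, and iodine followed by NaOMe effects Zweifel olefination with retention to the alkene F6. OsO4 (catalytic) with NaIO4 cleaves F6 to the aldehyde F7, which NaBH4 reduces at once to 29 to limit epimerisation at C3.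

Step 7. Most likely to go wrong: slow coupling or reduced facial selectivity because the migrating aryl group and the triflate are both ortho-oxygenated, and inhibition by residual bromide. The fallback sets lower C3 with a stoichiometric chiral carbenoid; it sets out from 10, 5 and 11 and returns at 14. Bromide 10 is lithiated and quenched with isopropoxy pinacolborane to the arylboronic ester F8. Triflate 5 and 11 give the styrene F9 by Suzuki–Miyaura coupling (PdCl2(dppf)), 9-BBN then NaOH/H2O2 gives the alcohol F10, and N,N-diisopropylcarbamoyl chloride gives the carbamate F11. Deprotonation of F11 with s-BuLi/(−)-sparteine, borylation with F8 (retention) and 1,2-shift with MgBr2·OEt2 on warming (inversion) lead by the established stereochemical course to the R boronate 14.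

Step 12. Most likely to go wrong: an exchange equilibrium that stops short of completion, or protodeboronation of the electron-rich styrenyl boron under Lewis acid. The fallback separates cleavage and esterification; it sets out from 22 and returns at 23. NaIO4 with NH4OAc in aqueous acetone destroys the pinacol and gives the alkenylboronic acid F12, which is condensed with the mac diol over MgSO4 in CH2Cl2 to 23.

## Further compounds

F1 | step 13 | 5-(benzyloxy)-2-[{4-(benzyloxy)-5-[(3R)-7-(benzyloxy)-3,4-dihydro-2H-chromen-3-yl]-2-methoxyphenyl}(hydroxy)methyl]phenol (both epimers at the carbinol carbon) | COc1cc(OCc2ccccc2)c([C@@H]2COc3cc(OCc4ccccc4)ccc3C2)cc1C(O)c1ccc(OCc2ccccc2)cc1O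
F2 | step 13 | 5-(benzyloxy)-2-[{4-(benzyloxy)-5-[(3R)-7-(benzyloxy)-3,4-dihydro-2H-chromen-3-yl]-2-methoxyphenyl}(4-methylbenzenesulfonyl)methyl]phenol (both epimers at the sulfonyl-bearing carbon) | COc1cc(OCc2ccccc2)c([C@@H]2COc3cc(OCc4ccccc4)ccc3C2)cc1C(c1ccc(OCc2ccccc2)cc1O)S(=O)(=O)c1ccc(C)cc1
F3 | step 13 | tert-butyl 2-[2-(benzyloxy)-4-methoxyphenyl]acetate | COc1ccc(CC(=O)OC(C)(C)C)c(OCc2ccccc2)c1
F4 | step 13 | 2-[2-(benzyloxy)-4-methoxyphenyl]acetic acid | COc1ccc(CC(=O)O)c(OCc2ccccc2)c1
F5 | step 13 | (3R,4S)-7-(benzyloxy)-4-{4-(benzyloxy)-5-[(3R)-7-(benzyloxy)-3,4-dihydro-2H-chromen-3-yl]-2-methoxyphenyl}-3-[2-(benzyloxy)-4-methoxyphenyl]-3,4-dihydro-2H-chromen-2-one | COc1ccc([C@@H]2C(=O)Oc3cc(OCc4ccccc4)ccc3[C@H]2c2cc([C@@H]3COc4cc(OCc5ccccc5)ccc4C3)c(OCc3ccccc3)cc2OC)c(OCc2ccccc2)c1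
F6 | step 14 | (3R,4S)-3-[2-(benzyloxy)-4-methoxyphenyl]-4-[4-(benzyloxy)-2-(methoxymethoxy)phenyl]-4-{4-(benzyloxy)-5-[(3R)-7-(benzyloxy)-3,4-dihydro-2H-chromen-3-yl]-2-methoxyphenyl}but-1-ene | COc1ccc([C@H](C=C)[C@@H](c2ccc(OCc3ccccc3)cc2OCOC)c2cc([C@@H]3COc4cc(OCc5ccccc5)ccc4C3)c(OCc3ccccc3)cc2OC)c(OCc2ccccc2)c1
F7 | step 14 | (2R,3S)-2-[2-(benzyloxy)-4-methoxyphenyl]-3-[4-(benzyloxy)-2-(methoxymethoxy)phenyl]-3-{4-(benzyloxy)-5-[(3R)-7-(benzyloxy)-3,4-dihydro-2H-chromen-3-yl]-2-methoxyphenyl}propanal | COc1ccc([C@H](C=O)[C@@H](c2ccc(OCc3ccccc3)cc2OCOC)c2cc([C@@H]3COc4cc(OCc5ccccc5)ccc4C3)c(OCc3ccccc3)cc2OC)c(OCc2ccccc2)c1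
F8 | step 7 | 2-[2-(benzyloxy)-5-(1,3-dioxolan-2-yl)-4-methoxyphenyl]-4,4,5,5-tetramethyl-1,3,2-dioxaborolane | COc1cc(OCc2ccccc2)c(B2OC(C)(C)C(C)(C)O2)cc1C1OCCO1
F9 | step 7 | 4-(benzyloxy)-1-ethenyl-2-(methoxymethoxy)benzene | C=Cc1ccc(OCc2ccccc2)cc1OCOC
F10 | step 7 | 2-[4-(benzyloxy)-2-(methoxymethoxy)phenyl]ethan-1-ol | OCCc1ccc(OCc2ccccc2)cc1OCOC
F11 | step 7 | 2-[4-(benzyloxy)-2-(methoxymethoxy)phenyl]ethyl N,N-diisopropylcarbamate | CC(C)N(C(C)C)C(=O)OCCc1ccc(OCc2ccccc2)cc1OCOC
F12 | step 12 | [(E)-2-{4-(benzyloxy)-5-[(3R)-7-(benzyloxy)-3,4-dihydro-2H-chromen-3-yl]-2-methoxyphenyl}ethenyl]boronic acid | COc1cc(OCc2ccccc2)c([C@@H]2COc3cc(OCc4ccccc4)ccc3C2)cc1/C=C/B(O)O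
A1 | alternative 1 | 2-[(3R)-7-(benzyloxy)-3,4-dihydro-2H-chromen-3-yl]-4-{(3R,4S)-7-(benzyloxy)-3-[2-(benzyloxy)-4-methoxyphenyl]-3,4-dihydro-2H-chromen-4-yl}-5-methoxyphenol | COc1ccc([C@@H]2COc3cc(OCc4ccccc4)ccc3[C@H]2c2cc([C@@H]3COc4cc(OCc5ccccc5)ccc4C3)c(O)cc2OC)c(OCc2ccccc2)c1
A2 | alternative 1 | (3E)-1-{(3R,4S)-7-(benzyloxy)-3-[2-(benzyloxy)-4-methoxyphenyl]-3,4-dihydro-2H-chromen-4-yl}-4-[(3R)-7-(benzyloxy)-3,4-dihydro-2H-chromen-3-yl]-1-diazobut-3-en-2-one | COc1ccc([C@@H]2COc3cc(OCc4ccccc4)ccc3[C@H]2C(=[N+]=[N-])C(=O)/C=C/[C@@H]2COc3cc(OCc4ccccc4)ccc3C2)c(OCc2ccccc2)c1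
A3 | alternative 1 | methoxyacetylene (methoxyethyne) | COC#C
A4 | alternative 2 | 2-[(1R)-1-{2-(benzyloxy)-5-[(3R,4S)-7-(benzyloxy)-3-[2-(benzyloxy)-4-methoxyphenyl]-3,4-dihydro-2H-chromen-4-yl]-4-methoxyphenyl}-2-[4-(benzyloxy)-2-(methoxymethoxy)phenyl]ethyl]-4,4,5,5-tetramethyl-1,3,2-dioxaborolane | COc1ccc([C@@H]2COc3cc(OCc4ccccc4)ccc3[C@H]2c2cc([C@@H](Cc3ccc(OCc4ccccc4)cc3OCOC)B3OC(C)(C)C(C)(C)O3)c(OCc3ccccc3)cc2OC)c(OCc2ccccc2)c1
A5 | alternative 2 | (3R,4S)-7-(benzyloxy)-4-[4-(benzyloxy)-5-bromo-2-methoxyphenyl]-3-[2-(benzyloxy)-4-methoxyphenyl]-3,4-dihydro-2H-chromene | COc1ccc([C@@H]2COc3cc(OCc4ccccc4)ccc3[C@H]2c2cc(Br)c(OCc3ccccc3)cc2OC)c(OCc2ccccc2)c1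
A6 | alternative 3 | (3R,4S)-7-(benzyloxy)-4-{4-(benzyloxy)-5-[(3R)-7-(benzyloxy)-3,4-dihydro-2H-chromen-3-yl]-2-methoxyphenyl}-3-[2-(benzyloxy)-4-methoxyphenyl]-3,4-dihydro-2H-chromen-2-one | COc1ccc([C@@H]2C(=O)Oc3cc(OCc4ccccc4)ccc3[C@H]2c2cc([C@@H]3COc4cc(OCc5ccccc5)ccc4C3)c(OCc3ccccc3)cc2OC)c(OCc2ccccc2)c1
A7 | alternative 3 | 2-[2-(benzyloxy)-4-methoxyphenyl]acetic acid | COc1ccc(CC(=O)O)c(OCc2ccccc2)c1
A8 | alternative 3 | 3-(benzyloxy)-6-({4-(benzyloxy)-5-[(3R)-7-(benzyloxy)-3,4-dihydro-2H-chromen-3-yl]-2-methoxyphenyl}methylidene)cyclohexa-2,4-dien-1-one (alkene geometry not defined) | COc1cc(OCc2ccccc2)c([C@@H]2COc3cc(OCc4ccccc4)ccc3C2)cc1C=C1C=CC(OCc2ccccc2)=CC1=O
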